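The flasks south-west and south-east were to be read at 3.0 h, twice the 90.0 min of my last readings, so I had to carry the earlier curves forward.

the same everywhere: electrophile 0.10 M

| flask | free base | protonated nucleophile | remark | time |
|---|---|---|---|---|
| spring | 0.078 M | 0.20 M | run made earlier |  |
| noon | 0.11 M | 0.20 M | run made earlier |  |
| south-west | 0.160 M | 0.200 M |  | 3.0 h |
| south-east | 0.0800 M | 0.200 M |  | 3.0 h |

| run | time / min | electrophile / % | target / % |
|---|---|---|---|
| spring | 8.00 | 97 | 0 |
| spring | 25.0 | 91 | 6 |
| spring | 40.0 | 91 | 4 |
| spring | 60.0 | 76 | 7 |
| spring | 90.0 | 73 | 13 |
| noon | 20.0 | 89 | 8 |
| noon | 40.0 | 88 | 6 |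
| noon | 50.0 | 81 | 9 |
| noon | 80.0 | 73 | 11 |
| noon | 90.0 | 74 | 13 |

(scatter of a reading: 2 percentage points)

- part of the electrophile that has reacted at the end, south-west
- part of the electrophile that has reacted at the end, south-east
- what raising the concentration of free base from its lowest to its highest value here does to the part of the electrophile that has reacted (changes below 5 percentage points count as none) (it rises / no change / it falls)

I read the last rows first. The spring run left 73% of its electrophile and the noon run 74%, although the noon run held 1.41 times the free base. That gap of 1 percentage point was smaller than the 2.8 points scatter of a difference between two readings, so the pair could not show whether free base mattered.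

I replaced each curve by its mean loss constant, the logarithm of charged over remaining electrophile divided by the time, a pseudo-first-order stand-in. The two last rows together gave 0.205 h⁻¹. I checked it against the readings at 40.0 min: it predicted 87.2% left, and the spring run read 91%, 1.89 standard deviations off, and the noon run 88%, 0.394 standard deviations off. Carried to 3.0 h, the constant gave me 46.0% reacted in both flasks. I expected no change with free base, but weakly, since the margin is 5 points and the runs resolved little better than that.

The forecast gave 49% for south-west, 48% for south-east and "no change", taking the loss as zero order in free base “Loss therefore looks about zero order in free base”. Its figures stood above mine.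

The flasks gave 49.6% in south-west and 39.6% in south-east: it rises, by 10 points.

    electrophile + nucleophile → acid set free + target (k = 1.20 M⁻¹ h⁻¹)
    nucleophile + acid set free ⇌ protonated nucleophile, settled at all times (K = 650 M⁻¹)
    acid set free + free base ⇌ salt of the base, settled at all times (K = 38000 M⁻¹)
    2 electrophile → self-condensation product (k = 0.610 M⁻¹ h⁻¹)

Reckoned back, south-west had a mean loss constant of 0.228 h⁻¹ and south-east 0.168 h⁻¹, with my 0.205 h⁻¹ between them. The single constant therefore overshot south-east by 6.4 points. Carried to south-west left until 12 h, 0.205 h⁻¹ predicts 8.54% of the electrophile left. That flask held 17% electrophile at 12.0 h, a mean loss constant of 0.146 h⁻¹.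

The earlier runs and the new flask stem from a simulated flask for an exercise; noise was put on by code.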